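Whether I read the flask at 20 s, as in ash, or at 40 s, as in alder, is the difference between these two recipes, so I must find out whether the later reading can still change anything.

common to all: substrate 5.0 × 10⁻⁴ M; gas phase 0.036 mM (held)

| run | time |
|---|---|
| ash | 20 s |
| alder | 40 s |

    2 dissolved gas → homo dimer (k1 = 5100 M⁻¹ s⁻¹)
    substrate → side product (k2 = 0.20 s⁻¹)
    substrate + dissolved gas → target (k3 = 7300 M⁻¹ s⁻¹)
    target ⇌ isomer of the product (K4 = 0.29, k4 = 1.8 s⁻¹)
    gas phase ⇌ dissolved gas, rate k5*(csat - [dissolved gas]) (k5 = 3.7 s⁻¹, csat = 0.036 mM)

1. which of these there is most of at the end, counted by the substrate in it, ash (isomer of the product / target / side product / substrate)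
2. which of these there is most of at the end, counted by the substrate in it, alder (isomer of the product / target / side product / substrate)
3. the largest of these amounts at the end, in percent of the substrate charged, ash
4. the largest of these amounts at the end, in percent of the substrate charged, alder

Substrate leaves by two exits: it turns into side product by itself, and dissolved gas captures it to target, a pseudo-first-order loss whose frequency is the capture constant times the level of dissolved gas. That level follows the substrate, since the half-life of dissolved gas by transfer, 0.187 s, which lasts as the substrate falls, is far shorter than the 3.5 s of substrate by the side step. In this quasi-steady state, the level is the transfer coefficient times the saturation concentration, divided by the sum of that coefficient, the capture loss and the dimer loss; the dimer loss contains the level itself, and I go round twice.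

I take the moment when half of the charge is left as standing for the run. Without the dimer loss the level is 2.41 × 10⁻⁵ M, and putting that back gives 2.31 × 10⁻⁵ M, so capture runs at 0.168 s⁻¹ against 0.20 s⁻¹ for the side step. The mid-run side share, the side constant divided by the sum of the side constant and the capture frequency, is 54.3%.

The captured rest divides by the equilibrium constant, whose relaxation half-life in ash is 0.0866 s, into 35.4% target and 10.3% isomer of the product, so I expect more side product than target in both flasks. Substrate has a half-life near 1.88 s, much shorter than the time of ash, which leaves about 0.0636% of it in ash, so I expect alder to read as ash does.

The forecast names side product for ash and side product for alder, at 54% and 54%, on the ground that “ash and alder end up the same”.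

The simulation gives side product at 55.2% in ash and side product at 55.2% in alder, against my mid-run side share of 54.3%. The neighbouring flask is ash with 2.0 × 10⁻⁴ M of substrate. Going round twice again gives 3.01 × 10⁻⁵ M, then 2.81 × 10⁻⁵ M, a higher level than in ash, and so a mid-run side share of 49.3%, lower than in ash. That neighbouring flask, read at 20.0 s, holds 51.1% side product against 37.9% target.

All constants are those of an exercise, and the outcome is calculated.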